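**Strategy**

Everything rests on building ring A of the flavanone onto ring E, so that the crowded C6–E6 bond is never made by coupling. Ring A is a phloroglucinol with oxygens on C5, C7 and C8a and ring E on C6 between O5 and O7. Thermal benzannulation of a 3-alkoxycyclobutenone (C5, C4a, C8a, C8) with an aryl siloxyalkyne (C6, C7) forms C5–C6, C7–C8 and C4a–C5 at once and leaves O5 free, O7 silylated and O8a as a 4-methoxybenzyl ether. The alkyne precursor is ring E bearing two benzyl ethers and a dioxolane-masked aldehyde for the later flavone. Ring C follows by Mitsunobu inversion and Friedel–Crafts closure.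

Key step: step 7

Remark on labels: flavanone atoms O1 to C8a (rings A, C, B); catechol ring E with E1 on the flavone and E6 on C6; flavone hetero ring F and benzo ring G.
Remark on the chemistry: the stereocenter C2 of the target is read as (R); the C6–E6 axis carries no descriptor in the target and is left uncontrolled.
Remark on the chemistry: once O5 and O7 carry the same group, C4a and C8 are equivalent, so only O8a has to be distinguished.

**Route**

Step 1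
Reactants: 1 3,4-bis(benzyloxy)benzaldehyde
Product: 2 4,5-bis(benzyloxy)-2-bromobenzaldehyde
Conditions: Br2, NaOAc, AcOH, 23 °C
Reagents that add atoms: bromine, BrBr
Why: Electrophilic aromatic bromination should go para to the C3 benzyloxy group, the one activated position not flanked by two substituents, while NaOAc buffers HBr so that the benzyl ethers survive.

Step 2
Reactants: 2 4,5-bis(benzyloxy)-2-bromobenzaldehyde
Product: 3 4,5-bis(benzyloxy)-2-[(trimethylsilyl)ethynyl]benzaldehyde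
Conditions: Me3SiC≡CH, Pd(PPh3)2Cl2 (3 mol%), CuI (3 mol%), Et3N, THF, 60 °C
Reagents that add atoms: ethynyltrimethylsilane, C#C[Si](C)(C)C
Why: Sonogashira coupling is run on the free aldehyde because the ortho formyl group speeds oxidative addition into the otherwise electron-rich aryl bromide.

Step 3
Reactants: 3 4,5-bis(benzyloxy)-2-[(trimethylsilyl)ethynyl]benzaldehyde
Product: 4 2-{4,5-bis(benzyloxy)-2-[(trimethylsilyl)ethynyl]phenyl}-1,3-dioxolane
Conditions: HOCH2CH2OH, TsOH·H2O (cat.), toluene, reflux (Dean–Stark)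
Reagents that add atoms: ethane-1,2-diol, OCCO
Why: Acid-catalysed acetalization with azeotropic removal of water masks the aldehyde against the strong bases of step 5, and the C-silyl alkyne is inert to these conditions.

Step 4
Reactants: 4 2-{4,5-bis(benzyloxy)-2-[(trimethylsilyl)ethynyl]phenyl}-1,3-dioxolane
Product: 5 2-[4,5-bis(benzyloxy)-2-ethynylphenyl]-1,3-dioxolane
Conditions: K2CO3 (cat.), MeOH–THF, 23 °C
Reagents that add atoms: none
Why: Base-catalysed methanolysis of the alkynyl C–Si bond (protodesilylation) should free the terminal alkyne without touching acetal or benzyl ethers.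

Step 5
Reactants: 5 2-[4,5-bis(benzyloxy)-2-ethynylphenyl]-1,3-dioxolane
Product: 8 2-{4,5-bis(benzyloxy)-2-[(triisopropylsilyloxy)ethynyl]phenyl}-1,3-dioxolane, via lithium acetylide 6 (not isolated), via lithium ynolate 7 (not isolated)
Conditions: t-BuOOH (1.0 equiv), LiN(SiMe3)2 (2.2 equiv), THF, −78 → 0 °C; then iPr3SiOTf (1.3 equiv), −78 → 0 °C
Reagents that add atoms: tert-butyl hydroperoxide, CC(C)(C)OO; triisopropylsilyl trifluoromethanesulfonate, CC(C)[Si](OS(=O)(=O)C(F)(F)F)(C(C)C)C(C)C; lithium bis(trimethylsilyl)amide, [Li]N([Si](C)(C)C)[Si](C)(C)C (lithium in 6 and 7 only)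
Why: Acetylide oxidation by electrophilic oxygen transfer from lithium tert-butyl peroxide should give the ynolate, and O-silylation with the hard, bulky silyl triflate then gives the siloxyalkyne.

Step 6
Reactants: 9 cyclobutane-1,3-dione
Product: 10 3-[(4-methoxybenzyl)oxy]cyclobut-2-en-1-one
Conditions: 4-MeOC6H4CH2OH, PPh3, DIAD, THF, 0 → 23 °C
Reagents that add atoms: 4-methoxybenzyl alcohol, COc1ccc(CO)cc1
Why: Mitsunobu O-alkylation of the strongly acidic enol of the 1,3-dione (a vinylogous acid) with a primary benzylic alcohol should give the vinylogous ester without heating the strained ring.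

Step 7
Reactants: 8 2-{4,5-bis(benzyloxy)-2-[(triisopropylsilyloxy)ethynyl]phenyl}-1,3-dioxolane; 10 3-[(4-methoxybenzyl)oxy]cyclobut-2-en-1-one (1.2 equiv)
Product: 15 2-[4,5-bis(benzyloxy)-2-(1,3-dioxolan-2-yl)phenyl]-5-[(4-methoxybenzyl)oxy]-3-(triisopropylsilyloxy)phenol, via vinylketene 11 (not isolated), via vinylcyclobutenone 12 (not isolated), via dienylketene 13 (not isolated), via cyclohexadienone 14 (not isolated)
Conditions: toluene (0.5 M), 80 °C, then 110 °C, argon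
Reagents that add atoms: none
Why: Heat opens 10 by four-electron electrocyclic ring opening to vinylketene 11, and the siloxyalkyne adds across the ketene C=C in a [2+2] cycloaddition that closes the transient four-membered ring of 12, its aryl-bearing carbon (future C6) bonding to the ketene carbonyl carbon (future C5) and its oxygen-bearing carbon (C7) to the ketene α-carbon (C8). A second four-electron opening gives dienylketene 13, which closes ring A by thermal disrotatory six-electron electrocyclization (C4a–C5), and dienone 14 tautomerizes to the phenol. The closest known reaction type is the Danheiser benzannulation of cyclobutenones with siloxyalkynes, which gives resorcinol monosilyl ethers. No stereocenter is created, since the sp3 carbon of 12 is lost on ring opening. The step needs regioselectivity in the [2+2], secured by the polarization of the ynol ether, and it needs the ketene to be trapped faster than it dimerizes, which the electron-rich alkyne at high concentration should ensure; the neutral conditions should spare acetal, benzyl and 4-methoxybenzyl groups.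

Step 8
Reactants: 15 2-[4,5-bis(benzyloxy)-2-(1,3-dioxolan-2-yl)phenyl]-5-[(4-methoxybenzyl)oxy]-3-(triisopropylsilyloxy)phenol
Product: 17 2-{4,5-bis(benzyloxy)-2-[2,6-bis(benzyloxy)-4-[(4-methoxybenzyl)oxy]phenyl]phenyl}-1,3-dioxolane, via O5-benzyl silyl ether 16 (not isolated)
Conditions: BnBr, K2CO3, DMF, 23 °C; then CsF, 50 °C
Reagents that add atoms: benzyl bromide, BrCc1ccccc1
Why: Williamson etherification of the free O5 phenol is followed by fluoride cleavage of the aryl silyl ether, and the cesium phenoxide released is benzylated in the same flask, so O5 and O7 become identical.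

Step 9
Reactants: 17 2-{4,5-bis(benzyloxy)-2-[2,6-bis(benzyloxy)-4-[(4-methoxybenzyl)oxy]phenyl]phenyl}-1,3-dioxolane
Product: 18 4,5-bis(benzyloxy)-2-{2,6-bis(benzyloxy)-4-[(4-methoxybenzyl)oxy]phenyl}benzaldehyde
Conditions: 0.5 M HCl (aq), THF, 23 °C
Reagents that add atoms: water, O
Why: Acid-catalysed acetal hydrolysis at room temperature should free the aldehyde, since aryl benzyl and 4-methoxybenzyl ethers are stable to dilute aqueous acid.

Step 10
Reactants: 19 2,4,6-trihydroxyacetophenone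
Product: 20 1-[2,4-bis(benzyloxy)-6-hydroxyphenyl]ethan-1-one
Conditions: BnBr (2.1 equiv), K2CO3, DMF, 23 °C
Reagents that add atoms: benzyl bromide, BrCc1ccccc1
Why: Williamson etherification with two equivalents of bromide should leave free the one hydroxyl that is hydrogen-bonded to the acetyl carbonyl, which is the least nucleophilic.

Step 11
Reactants: 18 4,5-bis(benzyloxy)-2-{2,6-bis(benzyloxy)-4-[(4-methoxybenzyl)oxy]phenyl}benzaldehyde; 20 1-[2,4-bis(benzyloxy)-6-hydroxyphenyl]ethan-1-one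
Product: 21 (2E)-1-[2,4-bis(benzyloxy)-6-hydroxyphenyl]-3-(4,5-bis(benzyloxy)-2-{2,6-bis(benzyloxy)-4-[(4-methoxybenzyl)oxy]phenyl}phenyl)prop-2-en-1-one
Conditions: KOH (aq), EtOH–THF, 23 °C
Reagents that add atoms: none
Why: Claisen–Schmidt condensation of the methyl ketone enolate with the non-enolizable aldehyde should give the E enone by dehydration into conjugation.

Step 12
Reactants: 21 (2E)-1-[2,4-bis(benzyloxy)-6-hydroxyphenyl]-3-(4,5-bis(benzyloxy)-2-{2,6-bis(benzyloxy)-4-[(4-methoxybenzyl)oxy]phenyl}phenyl)prop-2-en-1-one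
Product: 22 5,7-bis(benzyloxy)-2-(4,5-bis(benzyloxy)-2-{2,6-bis(benzyloxy)-4-[(4-methoxybenzyl)oxy]phenyl}phenyl)-4H-chromen-4-one
Conditions: I2 (10 mol%), DMSO, 130 °C
Reagents that add atoms: none
Why: Iodine-catalysed oxidative cyclization of the 2'-hydroxychalcone (oxa-Michael closure, α-iodination, loss of HI, DMSO reoxidizing iodide) should give rings F and G of the flavone.

Step 13
Reactants: 22 5,7-bis(benzyloxy)-2-(4,5-bis(benzyloxy)-2-{2,6-bis(benzyloxy)-4-[(4-methoxybenzyl)oxy]phenyl}phenyl)-4H-chromen-4-one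
Product: 23 5,7-bis(benzyloxy)-2-{4,5-bis(benzyloxy)-2-[2,6-bis(benzyloxy)-4-hydroxyphenyl]phenyl}-4H-chromen-4-one
Conditions: CF3CO2H (5 vol%), n-C12H25SH, CH2Cl2, 0 °C
Reagents that add atoms: none
Why: Acidolysis of the 4-methoxybenzyl aryl ether proceeds through the stabilized benzylic cation, which the thiol traps before it can alkylate ring A, while plain benzyl ethers do not ionize under these conditions.

Step 14
Reactants: 24 4-hydroxybenzoic acid
Product: 25 4-{[(benzyloxy)carbonyl]oxy}benzoic acid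
Conditions: BnOCOCl, NaOH (aq), 0 °C; then HCl (aq)
Reagents that add atoms: benzyl chloroformate, O=C(Cl)OCc1ccccc1
Why: Schotten–Baumann acylation should take place at the phenoxide, any mixed anhydride at the carboxylate hydrolysing back.

Step 15
Reactants: 25 4-{[(benzyloxy)carbonyl]oxy}benzoic acid
Product: 28 tert-butyl 3-(4-{[(benzyloxy)carbonyl]oxy}phenyl)-3-oxopropanoate, via acid chloride 26 (not isolated), via acylmalonate 27 (not isolated)
Conditions: (COCl)2, DMF (cat.), CH2Cl2, 23 °C; then KO2CCH2CO2t-Bu, MgCl2, Et3N, MeCN, 0 → 23 °C; 1 M HCl (aq)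
Reagents that add atoms: potassium 3-tert-butoxy-3-oxopropanoate, [K+].[O-]C(=O)CC(=O)OC(C)(C)C; oxalyl chloride, O=C(Cl)C(=O)Cl (chlorine in 26 only)
Why: Acid chloride formation, then magnesium-mediated C-acylation of the malonate half ester and decarboxylation on acidification, builds the β-keto ester without a nucleophilic base that would cleave the aryl carbonate.

Step 16
Reactants: 28 tert-butyl 3-(4-{[(benzyloxy)carbonyl]oxy}phenyl)-3-oxopropanoate
Product: 29 tert-butyl (3S)-3-(4-{[(benzyloxy)carbonyl]oxy}phenyl)-3-hydroxypropanoate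
Conditions: RuCl[(S,S)-TsDPEN](p-cymene) (1 mol%), HCO2H–Et3N (5:2), CH2Cl2, 30 °C
Reagents that add atoms: none
Why: Noyori-type asymmetric transfer hydrogenation of the aryl ketone; the (S,S)-diamine ligand, through its CH/π-organized six-membered transition state, should deliver hydride to the face that gives the (S) carbinol C3 (future C2).

Step 17
Reactants: 23 5,7-bis(benzyloxy)-2-{4,5-bis(benzyloxy)-2-[2,6-bis(benzyloxy)-4-hydroxyphenyl]phenyl}-4H-chromen-4-one; 29 tert-butyl (3S)-3-(4-{[(benzyloxy)carbonyl]oxy}phenyl)-3-hydroxypropanoate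
Product: 30 tert-butyl (3R)-3-(4-{[(benzyloxy)carbonyl]oxy}phenyl)-3-(3,5-bis(benzyloxy)-4-{4,5-bis(benzyloxy)-2-[5,7-bis(benzyloxy)-4-oxo-4H-chromen-2-yl]phenyl}phenoxy)propanoate
Conditions: PPh3, DIAD, toluene, 0 → 23 °C
Reagents that add atoms: none
Why: Mitsunobu etherification, in which the unhindered O8a phenoxide displaces the oxyphosphonium with inversion, should turn (S)-C3 into the (R) ether carbon (future C2), and the electron-withdrawing carbonate on ring B disfavours ionization at the benzylic carbon.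

Step 18
Reactants: 30 tert-butyl (3R)-3-(4-{[(benzyloxy)carbonyl]oxy}phenyl)-3-(3,5-bis(benzyloxy)-4-{4,5-bis(benzyloxy)-2-[5,7-bis(benzyloxy)-4-oxo-4H-chromen-2-yl]phenyl}phenoxy)propanoate
Product: 33 benzyl 4-[(2R)-5,7-bis(benzyloxy)-6-{4,5-bis(benzyloxy)-2-[5,7-bis(benzyloxy)-4-oxo-4H-chromen-2-yl]phenyl}-4-oxo-3,4-dihydro-2H-chromen-2-yl]phenyl carbonate, via carboxylic acid 31 (not isolated), via mixed anhydride 32 (not isolated)
Conditions: CF3CO2H, CH2Cl2, 0 °C; then (CF3CO)2O, 0 → 23 °C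
Reagents that add atoms: trifluoroacetic anhydride, O=C(OC(=O)C(F)(F)F)C(F)(F)F (trifluoroacetyl group in 32 only)
Why: Acidolysis of the tert-butyl ester, then intramolecular Friedel–Crafts acylation through the mixed trifluoroacetic anhydride, should close ring C at C4a (equivalent to C8) on the highly activated ring A without involving the stereocenter.

Step 19
Reactants: 33 benzyl 4-[(2R)-5,7-bis(benzyloxy)-6-{4,5-bis(benzyloxy)-2-[5,7-bis(benzyloxy)-4-oxo-4H-chromen-2-yl]phenyl}-4-oxo-3,4-dihydro-2H-chromen-2-yl]phenyl carbonate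
Product: 34 (2R)-6-[2-(5,7-dihydroxy-4-oxo-4H-chromen-2-yl)-4,5-dihydroxyphenyl]-5,7-dihydroxy-2-(4-hydroxyphenyl)-2,3-dihydro-4H-chromen-4-one
Conditions: H2 (1 atm), Pd/C, THF–MeOH, 23 °C
Reagents that add atoms: none
Why: Catalytic hydrogenolysis should remove the six benzyl ethers and the benzyl carbonate (with loss of CO2) under neutral conditions that leave C2 and both pyranone rings untouched.

**Compound list**

1 | 3,4-bis(benzyloxy)benzaldehyde | O=Cc1ccc(OCc2ccccc2)c(OCc2ccccc2)c1 | starting material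
2 | 4,5-bis(benzyloxy)-2-bromobenzaldehyde | O=Cc1cc(OCc2ccccc2)c(OCc2ccccc2)cc1Br | intermediate
3 | 4,5-bis(benzyloxy)-2-[(trimethylsilyl)ethynyl]benzaldehyde | O=Cc1cc(OCc2ccccc2)c(OCc2ccccc2)cc1C#C[Si](C)(C)C | intermediate
4 | 2-{4,5-bis(benzyloxy)-2-[(trimethylsilyl)ethynyl]phenyl}-1,3-dioxolane | C[Si](C)(C)C#Cc1cc(OCc2ccccc2)c(OCc2ccccc2)cc1C1OCCO1 | intermediate
5 | 2-[4,5-bis(benzyloxy)-2-ethynylphenyl]-1,3-dioxolane | C#Cc1cc(OCc2ccccc2)c(OCc2ccccc2)cc1C1OCCO1 | intermediate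
6 | {[4,5-bis(benzyloxy)-2-(1,3-dioxolan-2-yl)phenyl]ethynyl}lithium | [Li]C#Cc1cc(OCc2ccccc2)c(OCc2ccccc2)cc1C1OCCO1 | intermediate (not isolated)
7 | lithium 2-[4,5-bis(benzyloxy)-2-(1,3-dioxolan-2-yl)phenyl]ethyn-1-olate | [Li]OC#Cc1cc(OCc2ccccc2)c(OCc2ccccc2)cc1C1OCCO1 | intermediate (not isolated)
8 | 2-{4,5-bis(benzyloxy)-2-[(triisopropylsilyloxy)ethynyl]phenyl}-1,3-dioxolane | CC(C)[Si](C(C)C)(C(C)C)OC#Cc1cc(OCc2ccccc2)c(OCc2ccccc2)cc1C1OCCO1 | intermediate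
9 | cyclobutane-1,3-dione | O=C1CC(=O)C1 | starting material
10 | 3-[(4-methoxybenzyl)oxy]cyclobut-2-en-1-one | O=C1C=C(OCc2ccc(OC)cc2)C1 | intermediate
11 | 3-[(4-methoxybenzyl)oxy]buta-1,3-dien-1-one | C=C(OCc1ccc(OC)cc1)C=C=O | intermediate (not isolated)
12 | 2-[4,5-bis(benzyloxy)-2-(1,3-dioxolan-2-yl)phenyl]-4-{1-[(4-methoxybenzyl)oxy]ethenyl}-3-(triisopropylsilyloxy)cyclobut-2-en-1-one (racemic at C4) | O=C1C(c2cc(OCc3ccccc3)c(OCc3ccccc3)cc2C2OCCO2)=C(O[Si](C(C)C)(C(C)C)C(C)C)C1C(=C)OCc1ccc(OC)cc1 | intermediate (not isolated)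
13 | (3E)-2-[4,5-bis(benzyloxy)-2-(1,3-dioxolan-2-yl)phenyl]-5-[(4-methoxybenzyl)oxy]-3-(triisopropylsilyloxy)hexa-1,3,5-trien-1-one | O=C=C(c1cc(OCc2ccccc2)c(OCc2ccccc2)cc1C1OCCO1)/C(O[Si](C(C)C)(C(C)C)C(C)C)=C\C(=C)OCc1ccc(OC)cc1 | intermediate (not isolated)
14 | 2-[4,5-bis(benzyloxy)-2-(1,3-dioxolan-2-yl)phenyl]-5-[(4-methoxybenzyl)oxy]-3-(triisopropylsilyloxy)cyclohexa-2,4-dien-1-one | O=C1CC(OCc2ccc(OC)cc2)=CC(O[Si](C(C)C)(C(C)C)C(C)C)=C1c1cc(OCc2ccccc2)c(OCc2ccccc2)cc1C1OCCO1 | intermediate (not isolated)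
15 | 2-[4,5-bis(benzyloxy)-2-(1,3-dioxolan-2-yl)phenyl]-5-[(4-methoxybenzyl)oxy]-3-(triisopropylsilyloxy)phenol | Oc1cc(OCc2ccc(OC)cc2)cc(O[Si](C(C)C)(C(C)C)C(C)C)c1-c1cc(OCc2ccccc2)c(OCc2ccccc2)cc1C1OCCO1 | intermediate
16 | 2-{4,5-bis(benzyloxy)-2-[2-(benzyloxy)-4-[(4-methoxybenzyl)oxy]-6-(triisopropylsilyloxy)phenyl]phenyl}-1,3-dioxolane | COc1ccc(COc2cc(OCc3ccccc3)c(-c3cc(OCc4ccccc4)c(OCc4ccccc4)cc3C3OCCO3)c(O[Si](C(C)C)(C(C)C)C(C)C)c2)cc1 | intermediate (not isolated)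
17 | 2-{4,5-bis(benzyloxy)-2-[2,6-bis(benzyloxy)-4-[(4-methoxybenzyl)oxy]phenyl]phenyl}-1,3-dioxolane | COc1ccc(COc2cc(OCc3ccccc3)c(-c3cc(OCc4ccccc4)c(OCc4ccccc4)cc3C3OCCO3)c(OCc3ccccc3)c2)cc1 | intermediate
18 | 4,5-bis(benzyloxy)-2-{2,6-bis(benzyloxy)-4-[(4-methoxybenzyl)oxy]phenyl}benzaldehyde | COc1ccc(COc2cc(OCc3ccccc3)c(-c3cc(OCc4ccccc4)c(OCc4ccccc4)cc3C=O)c(OCc3ccccc3)c2)cc1 | intermediate
19 | 2,4,6-trihydroxyacetophenone | CC(=O)c1c(O)cc(O)cc1O | starting material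
20 | 1-[2,4-bis(benzyloxy)-6-hydroxyphenyl]ethan-1-one | CC(=O)c1c(O)cc(OCc2ccccc2)cc1OCc1ccccc1 | intermediate
21 | (2E)-1-[2,4-bis(benzyloxy)-6-hydroxyphenyl]-3-(4,5-bis(benzyloxy)-2-{2,6-bis(benzyloxy)-4-[(4-methoxybenzyl)oxy]phenyl}phenyl)prop-2-en-1-one | COc1ccc(COc2cc(OCc3ccccc3)c(-c3cc(OCc4ccccc4)c(OCc4ccccc4)cc3/C=C/C(=O)c3c(O)cc(OCc4ccccc4)cc3OCc3ccccc3)c(OCc3ccccc3)c2)cc1 | intermediate
22 | 5,7-bis(benzyloxy)-2-(4,5-bis(benzyloxy)-2-{2,6-bis(benzyloxy)-4-[(4-methoxybenzyl)oxy]phenyl}phenyl)-4H-chromen-4-one | COc1ccc(COc2cc(OCc3ccccc3)c(-c3cc(OCc4ccccc4)c(OCc4ccccc4)cc3-c3cc(=O)c4c(OCc5ccccc5)cc(OCc5ccccc5)cc4o3)c(OCc3ccccc3)c2)cc1 | intermediate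
23 | 5,7-bis(benzyloxy)-2-{4,5-bis(benzyloxy)-2-[2,6-bis(benzyloxy)-4-hydroxyphenyl]phenyl}-4H-chromen-4-one | Oc1cc(OCc2ccccc2)c(-c2cc(OCc3ccccc3)c(OCc3ccccc3)cc2-c2cc(=O)c3c(OCc4ccccc4)cc(OCc4ccccc4)cc3o2)c(OCc2ccccc2)c1 | intermediate
24 | 4-hydroxybenzoic acid | O=C(O)c1ccc(O)cc1 | starting material
25 | 4-{[(benzyloxy)carbonyl]oxy}benzoic acid | O=C(O)c1ccc(OC(=O)OCc2ccccc2)cc1 | intermediate
26 | 4-{[(benzyloxy)carbonyl]oxy}benzoyl chloride | O=C(Cl)c1ccc(OC(=O)OCc2ccccc2)cc1 | intermediate (not isolated)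
27 | 2-(4-{[(benzyloxy)carbonyl]oxy}benzoyl)-3-tert-butoxy-3-oxopropanoic acid (magnesium chelate in the flask) | CC(C)(C)OC(=O)C(C(=O)O)C(=O)c1ccc(OC(=O)OCc2ccccc2)cc1 | intermediate (not isolated)
28 | tert-butyl 3-(4-{[(benzyloxy)carbonyl]oxy}phenyl)-3-oxopropanoate | CC(C)(C)OC(=O)CC(=O)c1ccc(OC(=O)OCc2ccccc2)cc1 | intermediate
29 | tert-butyl (3S)-3-(4-{[(benzyloxy)carbonyl]oxy}phenyl)-3-hydroxypropanoate | CC(C)(C)OC(=O)C[C@H](O)c1ccc(OC(=O)OCc2ccccc2)cc1 | intermediate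
30 | tert-butyl (3R)-3-(4-{[(benzyloxy)carbonyl]oxy}phenyl)-3-(3,5-bis(benzyloxy)-4-{4,5-bis(benzyloxy)-2-[5,7-bis(benzyloxy)-4-oxo-4H-chromen-2-yl]phenyl}phenoxy)propanoate | CC(C)(C)OC(=O)C[C@@H](Oc1cc(OCc2ccccc2)c(-c2cc(OCc3ccccc3)c(OCc3ccccc3)cc2-c2cc(=O)c3c(OCc4ccccc4)cc(OCc4ccccc4)cc3o2)c(OCc2ccccc2)c1)c1ccc(OC(=O)OCc2ccccc2)cc1 | intermediate
31 | (3R)-3-(4-{[(benzyloxy)carbonyl]oxy}phenyl)-3-(3,5-bis(benzyloxy)-4-{4,5-bis(benzyloxy)-2-[5,7-bis(benzyloxy)-4-oxo-4H-chromen-2-yl]phenyl}phenoxy)propanoic acid | O=C(O)C[C@@H](Oc1cc(OCc2ccccc2)c(-c2cc(OCc3ccccc3)c(OCc3ccccc3)cc2-c2cc(=O)c3c(OCc4ccccc4)cc(OCc4ccccc4)cc3o2)c(OCc2ccccc2)c1)c1ccc(OC(=O)OCc2ccccc2)cc1 | intermediate (not isolated)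
32 | mixed anhydride of acid 31 and trifluoroacetic acid, (3R) | O=C(C[C@@H](Oc1cc(OCc2ccccc2)c(-c2cc(OCc3ccccc3)c(OCc3ccccc3)cc2-c2cc(=O)c3c(OCc4ccccc4)cc(OCc4ccccc4)cc3o2)c(OCc2ccccc2)c1)c1ccc(OC(=O)OCc2ccccc2)cc1)OC(=O)C(F)(F)F | intermediate (not isolated)
33 | benzyl 4-[(2R)-5,7-bis(benzyloxy)-6-{4,5-bis(benzyloxy)-2-[5,7-bis(benzyloxy)-4-oxo-4H-chromen-2-yl]phenyl}-4-oxo-3,4-dihydro-2H-chromen-2-yl]phenyl carbonate | O=C1C[C@H](c2ccc(OC(=O)OCc3ccccc3)cc2)Oc2cc(OCc3ccccc3)c(-c3cc(OCc4ccccc4)c(OCc4ccccc4)cc3-c3cc(=O)c4c(OCc5ccccc5)cc(OCc5ccccc5)cc4o3)c(OCc3ccccc3)c21 | intermediate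
34 | (2R)-6-[2-(5,7-dihydroxy-4-oxo-4H-chromen-2-yl)-4,5-dihydroxyphenyl]-5,7-dihydroxy-2-(4-hydroxyphenyl)-2,3-dihydro-4H-chromen-4-one | O=C1C[C@H](c2ccc(O)cc2)Oc2cc(O)c(-c3cc(O)c(O)cc3-c3cc(=O)c4c(O)cc(O)cc4o3)c(O)c21 | target

**Count**

Total steps: 19. Longest linear sequence: 14 steps (steps 1 to 5, 7 to 9, 11 to 13, 17 to 19).

**Steps most likely to fail**

Step 7. The [2+2] addition of the ortho-substituted aryl siloxyalkyne may be slow, so that the alkoxy vinylketene dimerizes or acylates the product phenol, or the second ring opening stalls. Fallback from 2, returning at 18: the C6–E6 bond is made by cross-coupling instead. Commercial 3,5-bis(benzyloxy)phenol is silylated (iPr3SiCl, imidazole, DMF) to [3,5-bis(benzyloxy)phenoxy]tri(propan-2-yl)silane F1. Directed ortho-lithiation between the two benzyloxy groups (n-BuLi, THF, 0 °C), which the bulky non-coordinating silyl ether should steer away from its own neighbours, and quenching with B(Oi-Pr)3 then aqueous acid gives [2,6-bis(benzyloxy)-4-(triisopropylsilyloxy)phenyl]boronic acid F2. Suzuki–Miyaura coupling of F2 with 2 (Pd(OAc)2, SPhos, K3PO4, toluene–H2O, 80 °C) gives 4,5-bis(benzyloxy)-2-[2,6-bis(benzyloxy)-4-(triisopropylsilyloxy)phenyl]benzaldehyde F3. Desilylative alkylation (4-methoxybenzyl chloride, CsF, DMF) then gives 18.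

Step 17. The activated β-hydroxy ester may eliminate to the cinnamate under Mitsunobu conditions, and partial ionization at the benzylic carbon may erode the configuration. Fallback from 23, returning at 34: C2 is set by catalyst-controlled C–C bond formation instead.
- C-Acetylation ortho to O8a (AcOH, (CF3CO)2O, CH2Cl2; then K2CO3, MeOH) gives 2-{2-[3-acetyl-2,6-bis(benzyloxy)-4-hydroxyphenyl]-4,5-bis(benzyloxy)phenyl}-5,7-bis(benzyloxy)-4H-chromen-4-one F4.
- Me2NCH(OMe)2 in toluene at 90 °C gives the (E)-3-(dimethylamino)prop-2-enoyl analogue of F4 (enaminone) F5, and HCl (aq) in CH2Cl2 closes it to 5,7-bis(benzyloxy)-6-{4,5-bis(benzyloxy)-2-[5,7-bis(benzyloxy)-4-oxo-4H-chromen-2-yl]phenyl}-4H-chromen-4-one F6.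
- Palladium-catalysed asymmetric conjugate addition of [4-(benzyloxy)phenyl]boronic acid (Pd(OCOCF3)2, (S)-t-BuPyOx, NH4PF6, H2O, 1,2-dichloroethane, 60 °C) should add only to the unsubstituted chromone and, by the facial model for cyclic enones, give (2R)-5,7-bis(benzyloxy)-2-[4-(benzyloxy)phenyl]-6-{4,5-bis(benzyloxy)-2-[5,7-bis(benzyloxy)-4-oxo-4H-chromen-2-yl]phenyl}-2,3-dihydro-4H-chromen-4-one F7.
- Hydrogenolysis (H2, Pd/C) then gives 34.

Step 12. Hot I2/DMSO may iodinate the electron-rich ring A and may cleave the 4-methoxybenzyl ether early. Fallback from 18, returning at 23: the flavone is built by acyl transfer and dehydration, with no oxidant. Pinnick oxidation (NaClO2, NaH2PO4, 2-methylbut-2-ene, t-BuOH–H2O) gives 4,5-bis(benzyloxy)-2-{2,6-bis(benzyloxy)-4-[(4-methoxybenzyl)oxy]phenyl}benzoic acid F8. Esterification with 20 (EDC·HCl, DMAP, CH2Cl2) gives 2-acetyl-3,5-bis(benzyloxy)phenyl 4,5-bis(benzyloxy)-2-{2,6-bis(benzyloxy)-4-[(4-methoxybenzyl)oxy]phenyl}benzoate F9. Baker–Venkataraman rearrangement (KOt-Bu, THF, 0 → 23 °C) gives 1-[2,4-bis(benzyloxy)-6-hydroxyphenyl]-3-(4,5-bis(benzyloxy)-2-{2,6-bis(benzyloxy)-4-[(4-methoxybenzyl)oxy]phenyl}phenyl)propane-1,3-dione F10. Acid (TsOH·H2O, n-C12H25SH, toluene, 80 °C) then effects cyclodehydration and removal of the 4-methoxybenzyl group together, giving 23.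

**Further compounds**

F1 | step 7 | [3,5-bis(benzyloxy)phenoxy]tri(propan-2-yl)silane | CC(C)[Si](Oc1cc(OCc2ccccc2)cc(OCc2ccccc2)c1)(C(C)C)C(C)C
F2 | step 7 | [2,6-bis(benzyloxy)-4-(triisopropylsilyloxy)phenyl]boronic acid | OB(O)c1c(OCc2ccccc2)cc(O[Si](C(C)C)(C(C)C)C(C)C)cc1OCc1ccccc1
F3 | step 7 | 4,5-bis(benzyloxy)-2-[2,6-bis(benzyloxy)-4-(triisopropylsilyloxy)phenyl]benzaldehyde | O=Cc1cc(OCc2ccccc2)c(OCc2ccccc2)cc1-c1c(OCc2ccccc2)cc(O[Si](C(C)C)(C(C)C)C(C)C)cc1OCc1ccccc1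
F4 | step 17 | 2-{2-[3-acetyl-2,6-bis(benzyloxy)-4-hydroxyphenyl]-4,5-bis(benzyloxy)phenyl}-5,7-bis(benzyloxy)-4H-chromen-4-one | CC(=O)c1c(O)cc(OCc2ccccc2)c(-c2cc(OCc3ccccc3)c(OCc3ccccc3)cc2-c2cc(=O)c3c(OCc4ccccc4)cc(OCc4ccccc4)cc3o2)c1OCc1ccccc1
F5 | step 17 | 2-(2-{2,6-bis(benzyloxy)-3-[(2E)-3-(dimethylamino)prop-2-enoyl]-4-hydroxyphenyl}-4,5-bis(benzyloxy)phenyl)-5,7-bis(benzyloxy)-4H-chromen-4-one | CN(C)/C=C/C(=O)c1c(O)cc(OCc2ccccc2)c(-c2cc(OCc3ccccc3)c(OCc3ccccc3)cc2-c2cc(=O)c3c(OCc4ccccc4)cc(OCc4ccccc4)cc3o2)c1OCc1ccccc1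
F6 | step 17 | 5,7-bis(benzyloxy)-6-{4,5-bis(benzyloxy)-2-[5,7-bis(benzyloxy)-4-oxo-4H-chromen-2-yl]phenyl}-4H-chromen-4-one | O=c1ccoc2cc(OCc3ccccc3)c(-c3cc(OCc4ccccc4)c(OCc4ccccc4)cc3-c3cc(=O)c4c(OCc5ccccc5)cc(OCc5ccccc5)cc4o3)c(OCc3ccccc3)c12
F7 | step 17 | (2R)-5,7-bis(benzyloxy)-2-[4-(benzyloxy)phenyl]-6-{4,5-bis(benzyloxy)-2-[5,7-bis(benzyloxy)-4-oxo-4H-chromen-2-yl]phenyl}-2,3-dihydro-4H-chromen-4-one | O=C1C[C@H](c2ccc(OCc3ccccc3)cc2)Oc2cc(OCc3ccccc3)c(-c3cc(OCc4ccccc4)c(OCc4ccccc4)cc3-c3cc(=O)c4c(OCc5ccccc5)cc(OCc5ccccc5)cc4o3)c(OCc3ccccc3)c21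
F8 | step 12 | 4,5-bis(benzyloxy)-2-{2,6-bis(benzyloxy)-4-[(4-methoxybenzyl)oxy]phenyl}benzoic acid | COc1ccc(COc2cc(OCc3ccccc3)c(-c3cc(OCc4ccccc4)c(OCc4ccccc4)cc3C(=O)O)c(OCc3ccccc3)c2)cc1
F9 | step 12 | 2-acetyl-3,5-bis(benzyloxy)phenyl 4,5-bis(benzyloxy)-2-{2,6-bis(benzyloxy)-4-[(4-methoxybenzyl)oxy]phenyl}benzoate | COc1ccc(COc2cc(OCc3ccccc3)c(-c3cc(OCc4ccccc4)c(OCc4ccccc4)cc3C(=O)Oc3cc(OCc4ccccc4)cc(OCc4ccccc4)c3C(C)=O)c(OCc3ccccc3)c2)cc1
F10 | step 12 | 1-[2,4-bis(benzyloxy)-6-hydroxyphenyl]-3-(4,5-bis(benzyloxy)-2-{2,6-bis(benzyloxy)-4-[(4-methoxybenzyl)oxy]phenyl}phenyl)propane-1,3-dione | COc1ccc(COc2cc(OCc3ccccc3)c(-c3cc(OCc4ccccc4)c(OCc4ccccc4)cc3C(=O)CC(=O)c3c(O)cc(OCc4ccccc4)cc3OCc3ccccc3)c(OCc3ccccc3)c2)cc1
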